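## The problem

The target is a guaiane. Ring A (C1–C5) is a 4-methylcyclopentenone carrying a tertiary hydroxyl at the ring-fusion carbon C1. Ring B (C1, C5–C10) is a cycloheptane carrying a free C6 hydroxyl, a C8 angelate, a C10 methyl and, on C7, a 2-acetoxyprop-2-yl group (C11).

Ring B holds five stereocentres (1R,6R,7S,8R,10S). The C6 hydroxyl, the C7–C11 bond, the C8 oxygen and the C10 methyl are all on one face, and the C1 hydroxyl is on the other. C1 is quaternary and vicinal to C10, so this pair has to be set early and in absolute terms. With a chiral catalyst it can then bias the face on which C7 and C8 are made, and the C7/C8 substituents can deliver the C6 oxygen.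

Several groups are fragile. The angelate isomerises to the tiglate under nucleophiles, base or heat. The tertiary acetate is slow to install and can migrate to a neighbouring hydroxyl. The ring-A β-hydroxy ketone and γ-hydroxy enone are open to retro-aldol cleavage and elimination, so the enone should be unveiled last.

A precursor with an exocyclic C5=C6 bond needs C7 cis to the more hindered C1, which olefination of a ketone cannot be trusted to give.

The enabling feature is that the C8 oxygen and C11 are cis and 1,3-related through C7. This is an acetone-aldol pattern that can be written as a cis-fused β-lactone spanning C7, C8 and C11, so ring B and this pair of centres can be formed together by aldol-lactonisation of an aldehyde acid.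

## Retrosynthesis

**26 to 24.** The C4=C5 bond and the C6 hydroxyl of target 26 are traced to the C5–C6 epoxide and a C3 carbinol in 24. Oxidation at C3 gives β,γ-epoxy ketone 25, which opens by E1cB elimination. Direct γ-hydroxylation of an enone would have to find the more hindered face of C6; here the oxygen is already in place. The forward step asks only for selective oxidation of one secondary alcohol and mild base.

**24 to 19.** Removing the two silyl ethers (23), the tertiary acetate (22), the angelate (20) and the epoxide oxygen leads to diol 19. The order is dictated by the hydroxyls. The epoxidation needs C8–OH and C11–OH free and the allylic C1 oxygen masked. The secondary C8 hydroxyl is acylated before the tertiary one. C6 stays hidden as the epoxide through both acylations.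

**19 to 18.** Cutting the two C11–CH3 bonds gives β-lactone 18. The lactone is the acetone aldol in latent form, with the cis relationship of C8–O and C7–C11 held in a four-membered ring.

**18 to 17 (key disconnection).** Cutting C7–C8 and the O–C11 acyl bond opens ring B and the lactone to aldehyde acid 17. Against an enolate aldol or a ketone reduction on the formed ring, this cut makes ring B, C7 and C8 in one operation and leaves a precursor whose only permanent stereocentres are C1 and C10. The forward reaction must close a seven-membered ring from an extended ammonium enolate at its α-carbon.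

**17 to 9.** The β,γ-unsaturated acid is traced through 16, 15 and 13 to lactol 11, acetal 10 and butenolide 9, by removing C11 (one-carbon homologation) and returning C7 to the carboxyl level. A Wittig reaction on a C5 ketone was rejected: the ketone is flanked by a quaternary and a tertiary carbon, it has a β-leaving group, and the required isomer is the more hindered one. In 9 the butenolide ring ties C7 to the C1 oxygen, so the C5=C6 geometry is not a matter of selectivity.

**9 to 7 and 8.** Cutting C1–C10 gives silyloxyfuran 7 and crotonaldehyde 8. One vinylogous Mukaiyama–Michael addition sets C1 and C10 and brings C8 in at the aldehyde level.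

**7 to 1 and 2.** The furan comes from enol lactone 6, keto acid 5 and keto ester 4. Cutting C4–CH3 and C5–C6 leads to the commercial enone 1 and benzyl bromoacetate 2. The C3 and C4 centres are auxiliary and are erased in the last step.

## Roads not taken

**Alternative 1:** Cut C8–C9 and postpone the C10 stereocentre. BF3·OEt2 would activate a C8 aldehyde for attack by the terminal carbon of a 2-(trimethylsilylmethyl)allyl unit on C1 (intramolecular Hosomi–Sakurai reaction). This gives A1, the hydroazulene with a C8 hydroxyl, a C10 exocyclic methylene and C6/C11 tied as an acetonide.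
- Merits: allylsilane–aldehyde closures to seven-membered rings are well documented, so the ring-forming event stands on firmer ground than the one chosen here. The C10 methyl could later be set by hydrogenation directed from the C1 oxygen, which would give the required trans relationship.
- Weak points: C6, C7 and C11 must be installed on an open chain next to ring A, with only remote control from C1. The C8 configuration rests on the conformational preference of one transition state. The Lewis acid meets an acetonide and two silyl ethers. The hydrogenation must distinguish the 1,1-disubstituted alkene from the tetrasubstituted one.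
- Comparison: A1 is better on precedent for the ring closure. The chosen plan sets against this that C7–C8 and the cis C8–O/C11 pair form in one step, and that no oxygenated stereotriad is carried through an acyclic stage.

**Alternative 2:** Cut C1–C2 in ring A. Rh2(OAc)4 would convert a (Z)-diazo enone into a carbenoid that inserts, with retention, into the silyloxy-activated C1–H bond. This gives A2, the 4-silyloxycyclopentenone with quaternary C1, the C10 stereocentre on a butenyl chain and C6 as a protected hydroxymethyl group.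
- Merits: insertion α to oxygen to close a five-membered ring is favourable. The C1/C10 pair could come from an aldehyde crotylation, which is at least as reliable as the organocatalytic addition used here. The ring-A hydroxy-enone is obtained directly.
- Weak points: the tetrasubstituted C4=C5 bond must carry C3 and C1 cis, which is the same kind of geometric problem that the chosen route removes with a ring. Cyclopropanation of the vinyl group and insertion next to the benzylic ether compete. Ring B with C6, C7 and C8 is still unmade while the sensitive hydroxy-enone is already present.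
- Comparison: better for ring A and C1, silent on ring B. The chosen plan spends its key step on ring B and the C7/C8 pair and reveals the enone last.

**Alternative 3:** Cut C1–C5 and C6–C7 together. An Achmatowicz reaction, acetylation and DBU-induced loss of acetate would give a 3-oxidopyrylium ylide that adds across a tethered (E)-vinylsilane in an intramolecular (5+2) cycloaddition. This gives A3, a hydroazulenone with an oxygen bridge between C1 and C7, a C8 ketone, a C9=C10 enone and a silyl group on C6.
- Merits: two rings and up to four stereocentres in one well-precedented step. The bridge supplies the C1 oxygen and the silane is a stereospecific hydroxyl equivalent. In bond-forming economy this is better than the chosen plan.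
- Weak points: the bridge oxygen sits on C7, where the target has hydrogen and C11. The C7–O bond must therefore be cleaved and C11 added afterwards by an aldol under substrate control. C8 (ketone reduction), C10 (enone reduction) and the ring-A enone (dehydrogenation) each add a redox step with its own selectivity question.
- Comparison: A3 reaches the bicycle faster. The chosen plan has C11 in place as the lactone carbonyl and needs only one stereoselective oxidation after the key step; in exchange it accepts a ring closure without direct precedent.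

Key step: step 12

Remark: atoms are numbered as in guaiane throughout (ring A = C1–C5; ring B = C1, C5–C10; C11 on C7). The ring-A centres C3 and C4 of the intermediates are temporary, and their CIP labels change with the neighbouring substituents.

## Route

Step 1
Reactants: 1 (S)-4-[(tert-butyldimethylsilyl)oxy]cyclopent-2-en-1-one; 2 benzyl bromoacetate
Product: 4 benzyl 2-[(1S,2S,3S)-3-[(tert-butyldimethylsilyl)oxy]-2-methyl-5-oxocyclopentyl]acetate, via lithium enolate 3 (not isolated)
Conditions: Me2CuLi, THF, −78 °C; then 2, HMPA, −78 → −30 °C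
Reagents that add atoms: lithium dimethylcuprate, [Li+].C[Cu-]C
Why: Tandem cuprate conjugate addition–enolate alkylation (three-component coupling) on a 4-silyloxycyclopentenone: the methyl group enters anti to the silyloxy group and the enolate is alkylated anti to the new methyl, so the ring should be all-trans; C3 and C4 are auxiliary centres that disappear in step 18.

Step 2
Reactants: 4 benzyl 2-[(1S,2S,3S)-3-[(tert-butyldimethylsilyl)oxy]-2-methyl-5-oxocyclopentyl]acetate
Product: 5 2-[(1S,2S,3S)-3-[(tert-butyldimethylsilyl)oxy]-2-methyl-5-oxocyclopentyl]acetic acid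
Conditions: H2 (1 atm), Pd/C, EtOAc, 23 °C
Reagents that add atoms: none
Why: Hydrogenolysis of the benzyl ester; neutral conditions keep the β-silyloxy ketone away from base, which could eliminate the silyloxy group.

Step 3
Reactants: 5 2-[(1S,2S,3S)-3-[(tert-butyldimethylsilyl)oxy]-2-methyl-5-oxocyclopentyl]acetic acid
Product: 6 (4S,5S)-5-[(tert-butyldimethylsilyl)oxy]-4-methyl-3,4,5,6-tetrahydro-2H-cyclopenta[b]furan-2-one
Conditions: Ac2O, NaOAc, 70 °C
Reagents that add atoms: none
Why: Enol lactonisation of a γ-keto acid by way of the mixed anhydride and the pseudo-acid acetate; elimination towards the more substituted C5 should give the ring-fusion (C1=C5) enol lactone, the isomer that can aromatise in step 4.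

Step 4
Reactants: 6 (4S,5S)-5-[(tert-butyldimethylsilyl)oxy]-4-methyl-3,4,5,6-tetrahydro-2H-cyclopenta[b]furan-2-one
Product: 7 (4S,5S)-5-[(tert-butyldimethylsilyl)oxy]-4-methyl-2-[(triisopropylsilyl)oxy]-5,6-dihydro-4H-cyclopenta[b]furan
Conditions: iPr3SiOTf, Et3N, CH2Cl2, 0 °C
Reagents that add atoms: triisopropylsilyl trifluoromethanesulfonate, CC(C)[Si](C(C)C)(C(C)C)OS(=O)(=O)C(F)(F)F
Why: Soft enolisation and O-silylation of a 2(3H)-furanone gives the aromatic 2-silyloxyfuran, a vinylogous enol ether whose nucleophilic carbon is C1.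

Step 5
Reactants: 7 (4S,5S)-5-[(tert-butyldimethylsilyl)oxy]-4-methyl-2-[(triisopropylsilyl)oxy]-5,6-dihydro-4H-cyclopenta[b]furan; 8 (E)-but-2-enal (crotonaldehyde)
Product: 9 (3S)-3-[(4S,5S,6aR)-5-[(tert-butyldimethylsilyl)oxy]-4-methyl-2-oxo-4,5,6,6a-tetrahydro-2H-cyclopenta[b]furan-6a-yl]butanal
Conditions: (2R,5R)-5-benzyl-2-tert-butyl-3-methylimidazolidin-4-one·2,4-dinitrobenzoic acid (20 mol %), CH2Cl2/H2O, −70 °C
Reagents that add atoms: none
Why: Organocatalytic vinylogous Mukaiyama–Michael addition: the imidazolidinone turns 8 into an iminium ion with one face shielded, so that furan C1 adds to the face that makes C10 (S), and C1 is attacked anti to the C4 methyl to give (1R); water removes the silyl group and releases the catalyst. The reaction type is established for 5-alkyl-2-silyloxyfurans and crotonaldehyde, where acid cocatalyst and solvent set the relative topicity of the two new centres. The butenolide ring ties C7 to the C1 oxygen and so fixes the later C5=C6 geometry.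

Step 6
Reactants: 9 (3S)-3-[(4S,5S,6aR)-5-[(tert-butyldimethylsilyl)oxy]-4-methyl-2-oxo-4,5,6,6a-tetrahydro-2H-cyclopenta[b]furan-6a-yl]butanal
Product: 10 (4S,5S,6aR)-5-[(tert-butyldimethylsilyl)oxy]-6a-[(2S)-4,4-dimethoxybutan-2-yl]-4-methyl-4,5,6,6a-tetrahydro-2H-cyclopenta[b]furan-2-one
Conditions: HC(OMe)3, PPTS (cat.), MeOH, 23 °C
Reagents that add atoms: trimethyl orthoformate, COC(OC)OC
Why: Acid-catalysed acetalisation masks the C8 aldehyde for the hydride, ylide and oxidation steps that follow.

Step 7
Reactants: 10 (4S,5S,6aR)-5-[(tert-butyldimethylsilyl)oxy]-6a-[(2S)-4,4-dimethoxybutan-2-yl]-4-methyl-4,5,6,6a-tetrahydro-2H-cyclopenta[b]furan-2-one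
Product: 11 (4S,5S,6aR)-5-[(tert-butyldimethylsilyl)oxy]-6a-[(2S)-4,4-dimethoxybutan-2-yl]-4-methyl-4,5,6,6a-tetrahydro-2H-cyclopenta[b]furan-2-ol (both anomers)
Conditions: iBu2AlH, CH2Cl2, −78 °C
Reagents that add atoms: none
Why: Low-temperature hydride reduction of a lactone stops at the lactol; because C1 is quaternary the dihydrofuranol cannot aromatise, and the ring keeps C5=C6 in the required geometry (the hemiacetal centre is consumed in step 8).

Step 8
Reactants: 11 (4S,5S,6aR)-5-[(tert-butyldimethylsilyl)oxy]-6a-[(2S)-4,4-dimethoxybutan-2-yl]-4-methyl-4,5,6,6a-tetrahydro-2H-cyclopenta[b]furan-2-ol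
Product: 13 (5Z)-diene bis-silyl ether: cyclopentane C1–C5 with OSiEt3 and the (2S)-4,4-dimethoxybutan-2-yl chain on C1, OSi(tBu)Me2 on C3, CH3 on C4 and the exocyclic (Z)-C5=C6–C7H=C11H2 unit (1R,3S,4S,10S), via potassium alkoxide 12 (not isolated)
Conditions: Ph3PCH3Br, KN(SiMe3)2, THF, 0 → 23 °C; then Et3SiCl, 0 °C
Reagents that add atoms: methyltriphenylphosphonium bromide, C[P+](c1ccccc1)(c1ccccc1)c1ccccc1.[Br-]; chlorotriethylsilane, CC[Si](Cl)(CC)CC
Why: Wittig methylenation of the ring-opened hydroxy-enal form of the lactol gives the diene with the (5Z) geometry inherited from the ring, and the tertiary potassium alkoxide left behind is silylated in the same flask; a silyl chloride is used because silyl triflates attack dimethyl acetals.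

Step 9
Reactants: 13 (5Z)-diene bis-silyl ether
Product: 15 (5Z)-homoallylic alcohol: as 13 but with the side chain C5=C6H–C7H2–C11H2OH (1R,3S,4S,10S), via alkylborane 14 (not isolated)
Conditions: 9-BBN, THF, 0 → 23 °C; then NaOH, H2O2, 0 °C
Reagents that add atoms: hydrogen peroxide, OO
Why: Hydroboration–oxidation: the bulky dialkylborane adds only to the monosubstituted terminus of the diene and places boron on C11, giving the primary alcohol without touching the trisubstituted C5=C6 bond.

Step 10
Reactants: 15 (5Z)-homoallylic alcohol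
Product: 16 (5Z)-acetal acid: as 15 but with the side chain C5=C6H–C7H2–C11OOH (1R,3S,4S,10S)
Conditions: TEMPO (cat.), NaClO2, NaOCl (cat.), MeCN/phosphate buffer (pH 6.7), 35 °C
Reagents that add atoms: sodium chlorite, [Na+].[O-]Cl=O
Why: Nitroxyl-catalysed oxidation of the primary alcohol with chlorite as terminal oxidant gives the acid directly at near-neutral pH, which spares the acetal and silyl ethers and leaves the β,γ-unsaturated aldehyde little time to conjugate.

Step 11
Reactants: 16 (5Z)-acetal acid
Product: 17 aldehyde acid: (Z)-4-(cyclopentylidene)but-3-enoic acid whose ring (C1–C5) carries OSiEt3 and the (2S)-4-oxobutan-2-yl chain on C1, OSi(tBu)Me2 on C3 and CH3 on C4 (1R,3S,4S,10S,5Z)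
Conditions: PPTS, acetone/H2O, 40 °C
Reagents that add atoms: water, O
Why: Mild acid-catalysed hydrolysis of the dimethyl acetal releases the C8 aldehyde; the tertiary triethylsilyl and secondary tert-butyldimethylsilyl ethers are expected to survive pyridinium tosylate.

Step 12
Reactants: 17 aldehyde acid
Product: 18 tricyclic β-lactone: hydroazulene with C5=C6, OSiEt3 on C1, OSi(tBu)Me2 on C3, CH3 on C4 and C10, and a cis-fused β-lactone whose oxygen is on C8 and whose carbonyl carbon (C11) is on C7 (1R,3S,4S,7S,8R,10S)
Conditions: 2-chloro-1-methylpyridinium iodide, iPr2NEt, O-trimethylsilylquinidine (20 mol %), MeCN, 23 °C, slow addition of 17 (final 0.005 M)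
Reagents that add atoms: none
Why: Proposed new method: the pyridinium salt converts the carboxyl group of 17 into an acyloxypyridinium ester, acyl transfer to the quinuclidine nitrogen of the catalyst gives an acylammonium ion whose allylic C7–H is removed by iPr2NEt, and the ammonium enolate adds through C7 to the C8 aldehyde before the aldolate oxygen attacks C11 and expels the catalyst; the closest known reaction type is the intramolecular nucleophile-catalysed aldol-lactonisation of aldehyde acids, established for cyclopentane- and cyclohexane-fused β-lactones but not for a seven-membered carbocycle or a β,γ-unsaturated acid. Ring B closes by a 7-(enolexo)-exo-trig aldol addition, helped by the (Z)-C5=C6 bond and the quaternary C1, which hold both chains on the same side of ring A, and the β-lactone closes by 4-exo-trig acyl substitution. C7 and C8 are created together: their cis relationship should follow because only the syn aldolate is placed to lactonise, the aldol step being reversible and the lactonisation not. Their sense relative to C1/C10 is chosen by the cinchona catalyst, whose bulky ammonium unit on C11 is also kept away from the C1 silyloxy group. The step needs α- and not γ-reactivity of the extended enolate: the γ-carbon C5 is fully substituted and next to the quaternary C1, so bond formation there would have to build two adjacent quaternary centres. It also needs cyclisation to outrun dimerisation, which slow addition at high dilution is meant to secure.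

Step 13
Reactants: 18 tricyclic β-lactone
Product: 19 (1R,3S,4S,7S,8R,10S)-3-[(tert-butyldimethylsilyl)oxy]-1-[(triethylsilyl)oxy]guai-5-ene-8,11-diol
Conditions: MeMgBr, CeCl3, THF, −78 → −20 °C
Reagents that add atoms: methylmagnesium bromide, C[Mg]Br
Why: Double addition of a methyl organometallic to the lactone carbonyl (acyl–oxygen cleavage, then addition to the methyl ketone) turns C11 into the dimethyl carbinol and frees the C8 hydroxyl; CeCl3 lowers the basicity so that C7 is not enolised and the transient β-alkoxy ketone does not undergo retro-aldol ring opening. C7 and C8 keep their configuration.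

Step 14
Reactants: 19 (1R,3S,4S,7S,8R,10S)-3-[(tert-butyldimethylsilyl)oxy]-1-[(triethylsilyl)oxy]guai-5-ene-8,11-diol
Product: 20 (1R,3S,4R,5R,6R,7R,8R,10S)-3-[(tert-butyldimethylsilyl)oxy]-5,6-epoxy-1-[(triethylsilyl)oxy]guaiane-8,11-diol
Conditions: VO(acac)2 (5 mol %), tBuOOH, CH2Cl2, 0 → 23 °C
Reagents that add atoms: tert-butyl hydroperoxide, CC(C)(C)OO
Why: Hydroxyl-directed epoxidation by a vanadium peroxo complex: C8–OH and C11–OH are both homoallylic to C5=C6 and lie on the same face, so oxygen should be delivered cis to them, while the allylic C1 oxygen, which would direct to the other face, is silylated.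

Step 15
Reactants: 20 (1R,3S,4R,5R,6R,7R,8R,10S)-3-[(tert-butyldimethylsilyl)oxy]-5,6-epoxy-1-[(triethylsilyl)oxy]guaiane-8,11-diol; 21 angelic acid [(Z)-2-methylbut-2-enoic acid]
Product: 22 (1R,3S,4R,5R,6R,7R,8R,10S)-3-[(tert-butyldimethylsilyl)oxy]-5,6-epoxy-11-hydroxy-1-[(triethylsilyl)oxy]guaian-8-yl (Z)-2-methylbut-2-enoate
Conditions: 2,4,6-Cl3C6H2COCl, Et3N, toluene, 23 → 70 °C
Reagents that add atoms: none
Why: Yamaguchi esterification through the mixed 2,4,6-trichlorobenzoic anhydride of angelic acid, run without a nucleophilic catalyst to keep the (Z) geometry; the secondary C8 hydroxyl reacts and the tertiary C11 hydroxyl does not.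

Step 16
Reactants: 22 (1R,3S,4R,5R,6R,7R,8R,10S)-3-[(tert-butyldimethylsilyl)oxy]-5,6-epoxy-11-hydroxy-1-[(triethylsilyl)oxy]guaian-8-yl (Z)-2-methylbut-2-enoate
Product: 23 (1R,3S,4R,5R,6R,7R,8R,10S)-11-acetoxy-3-[(tert-butyldimethylsilyl)oxy]-5,6-epoxy-1-[(triethylsilyl)oxy]guaian-8-yl (Z)-2-methylbut-2-enoate
Conditions: Ac2O, DMAP, Et3N, CH2Cl2, 23 → 40 °C
Reagents that add atoms: acetic anhydride, CC(=O)OC(C)=O
Why: DMAP-catalysed acetylation of the remaining tertiary alcohol; C6 is still masked as the epoxide and C1/C3 as silyl ethers, so no other hydroxyl competes.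

Step 17
Reactants: 23 (1R,3S,4R,5R,6R,7R,8R,10S)-11-acetoxy-3-[(tert-butyldimethylsilyl)oxy]-5,6-epoxy-1-[(triethylsilyl)oxy]guaian-8-yl (Z)-2-methylbut-2-enoate
Product: 24 (1R,3S,4R,5R,6R,7R,8R,10S)-11-acetoxy-5,6-epoxy-1,3-dihydroxyguaian-8-yl (Z)-2-methylbut-2-enoate
Conditions: Bu4NF, AcOH, THF, 0 → 23 °C
Reagents that add atoms: none
Why: Fluoride cleaves both silyl ethers; buffering with acetic acid keeps the medium non-basic so that the esters do not migrate and the C1 alkoxide does not open the neighbouring epoxide (Payne rearrangement).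

Step 18
Reactants: 24 (1R,3S,4R,5R,6R,7R,8R,10S)-11-acetoxy-5,6-epoxy-1,3-dihydroxyguaian-8-yl (Z)-2-methylbut-2-enoate
Product: 26 (1R,6R,7S,8R,10S)-11-acetoxy-1,6-dihydroxy-3-oxoguai-4-en-8-yl (Z)-2-methylbut-2-enoate (CNP0273287.1), via β,γ-epoxy ketone 25 (not isolated)
Conditions: Dess–Martin periodinane, CH2Cl2, 0 → 23 °C; then Et3N, 23 °C
Reagents that add atoms: none
Why: Dess–Martin oxidation affects only the secondary C3 hydroxyl; in the resulting β,γ-epoxy ketone the C4–H is acidic, and mild base opens the epoxide by E1cB elimination, which creates the C4=C5 enone and releases the C6 hydroxyl with the configuration set in step 14. The auxiliary centres C3 and C4 vanish here.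

## Compound list

1 | (S)-4-[(tert-butyldimethylsilyl)oxy]cyclopent-2-en-1-one | O=C1C=C[C@@H](O[Si](C)(C)C(C)(C)C)C1 | starting material
2 | benzyl bromoacetate | BrCC(=O)OCc1ccccc1 | starting material
3 | lithium (3S,4S)-4-[(tert-butyldimethylsilyl)oxy]-3-methylcyclopent-1-en-1-olate | [Li+].[O-]C1=C[C@H](C)[C@@H](O[Si](C)(C)C(C)(C)C)C1 | intermediate
4 | benzyl 2-[(1S,2S,3S)-3-[(tert-butyldimethylsilyl)oxy]-2-methyl-5-oxocyclopentyl]acetate | O=C1C[C@H](O[Si](C)(C)C(C)(C)C)[C@@H](C)[C@@H]1CC(=O)OCc2ccccc2 | intermediate
5 | 2-[(1S,2S,3S)-3-[(tert-butyldimethylsilyl)oxy]-2-methyl-5-oxocyclopentyl]acetic acid | O=C1C[C@H](O[Si](C)(C)C(C)(C)C)[C@@H](C)[C@@H]1CC(=O)O | intermediate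
6 | (4S,5S)-5-[(tert-butyldimethylsilyl)oxy]-4-methyl-3,4,5,6-tetrahydro-2H-cyclopenta[b]furan-2-one | O=C1CC2=C(O1)C[C@H](O[Si](C)(C)C(C)(C)C)[C@H]2C | intermediate
7 | (4S,5S)-5-[(tert-butyldimethylsilyl)oxy]-4-methyl-2-[(triisopropylsilyl)oxy]-5,6-dihydro-4H-cyclopenta[b]furan | CC(C)[Si](C(C)C)(C(C)C)Oc1cc2c(o1)C[C@H](O[Si](C)(C)C(C)(C)C)[C@H]2C | intermediate
8 | (E)-but-2-enal (crotonaldehyde) | C/C=C/C=O | starting material
9 | (3S)-3-[(4S,5S,6aR)-5-[(tert-butyldimethylsilyl)oxy]-4-methyl-2-oxo-4,5,6,6a-tetrahydro-2H-cyclopenta[b]furan-6a-yl]butanal | O=CC[C@H](C)[C@]12C[C@H](O[Si](C)(C)C(C)(C)C)[C@@H](C)C1=CC(=O)O2 | intermediate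
10 | (4S,5S,6aR)-5-[(tert-butyldimethylsilyl)oxy]-6a-[(2S)-4,4-dimethoxybutan-2-yl]-4-methyl-4,5,6,6a-tetrahydro-2H-cyclopenta[b]furan-2-one | COC(OC)C[C@H](C)[C@]12C[C@H](O[Si](C)(C)C(C)(C)C)[C@@H](C)C1=CC(=O)O2 | intermediate
11 | (4S,5S,6aR)-5-[(tert-butyldimethylsilyl)oxy]-6a-[(2S)-4,4-dimethoxybutan-2-yl]-4-methyl-4,5,6,6a-tetrahydro-2H-cyclopenta[b]furan-2-ol (both anomers at the hemiacetal carbon) | COC(OC)C[C@H](C)[C@]12C[C@H](O[Si](C)(C)C(C)(C)C)[C@@H](C)C1=CC(O)O2 | intermediate
12 | potassium (1R,2Z,3S,4S)-4-[(tert-butyldimethylsilyl)oxy]-1-[(2S)-4,4-dimethoxybutan-2-yl]-3-methyl-2-(prop-2-en-1-ylidene)cyclopentan-1-olate | COC(OC)C[C@H](C)[C@]1([O-])C[C@H](O[Si](C)(C)C(C)(C)C)[C@@H](C)/C1=C/C=C.[K+] | intermediate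
13 | O-triethylsilyl ether of the alcohol of 12 [(5Z)-diene; 1R,3S,4S,10S] | COC(OC)C[C@H](C)[C@]1(O[Si](CC)(CC)CC)C[C@H](O[Si](C)(C)C(C)(C)C)[C@@H](C)/C1=C/C=C | intermediate
14 | B-alkyl-9-borabicyclo[3.3.1]nonane from 13 (boron on C11; 1R,3S,4S,10S,5Z) | COC(OC)C[C@H](C)[C@]1(O[Si](CC)(CC)CC)C[C@H](O[Si](C)(C)C(C)(C)C)[C@@H](C)/C1=C/CCB1C2CCCC1CCC2 | intermediate
15 | (5Z)-homoallylic alcohol: 13 with side chain C5=C6H–C7H2–C11H2OH (1R,3S,4S,10S) | COC(OC)C[C@H](C)[C@]1(O[Si](CC)(CC)CC)C[C@H](O[Si](C)(C)C(C)(C)C)[C@@H](C)/C1=C/CCO | intermediate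
16 | (5Z)-acetal acid: 15 with C11 as CO2H (1R,3S,4S,10S) | COC(OC)C[C@H](C)[C@]1(O[Si](CC)(CC)CC)C[C@H](O[Si](C)(C)C(C)(C)C)[C@@H](C)/C1=C/CC(=O)O | intermediate
17 | aldehyde acid: (Z)-4-(cyclopentylidene)but-3-enoic acid with OSiEt3 and (2S)-4-oxobutan-2-yl on C1, OSi(tBu)Me2 on C3, CH3 on C4 (1R,3S,4S,10S,5Z) | O=CC[C@H](C)[C@]1(O[Si](CC)(CC)CC)C[C@H](O[Si](C)(C)C(C)(C)C)[C@@H](C)/C1=C/CC(=O)O | intermediate
18 | tricyclic β-lactone: hydroazulene with C5=C6, C1–OSiEt3, C3–OSi(tBu)Me2, C4 and C10 methyls, cis-fused β-lactone O(C8)–C11(=O)–C7 (1R,3S,4S,7S,8R,10S) | O=C1O[C@@H]2C[C@H](C)[C@]3(O[Si](CC)(CC)CC)C[C@H](O[Si](C)(C)C(C)(C)C)[C@@H](C)C3=C[C@H]12 | intermediate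
19 | (1R,3S,4S,7S,8R,10S)-3-[(tert-butyldimethylsilyl)oxy]-1-[(triethylsilyl)oxy]guai-5-ene-8,11-diol | O[C@@H]1C[C@H](C)[C@]2(O[Si](CC)(CC)CC)C[C@H](O[Si](C)(C)C(C)(C)C)[C@@H](C)C2=C[C@@H]1C(C)(C)O | intermediate
20 | (1R,3S,4R,5R,6R,7R,8R,10S)-3-[(tert-butyldimethylsilyl)oxy]-5,6-epoxy-1-[(triethylsilyl)oxy]guaiane-8,11-diol | O[C@@H]1C[C@H](C)[C@]2(O[Si](CC)(CC)CC)C[C@H](O[Si](C)(C)C(C)(C)C)[C@@H](C)[C@]23O[C@@H]3[C@@H]1C(C)(C)O | intermediate
21 | angelic acid [(Z)-2-methylbut-2-enoic acid] | C/C=C(/C)C(=O)O | starting material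
22 | (1R,3S,4R,5R,6R,7R,8R,10S)-3-[(tert-butyldimethylsilyl)oxy]-5,6-epoxy-11-hydroxy-1-[(triethylsilyl)oxy]guaian-8-yl (Z)-2-methylbut-2-enoate | C/C=C(/C)C(=O)O[C@@H]1C[C@H](C)[C@]2(O[Si](CC)(CC)CC)C[C@H](O[Si](C)(C)C(C)(C)C)[C@@H](C)[C@]23O[C@@H]3[C@@H]1C(C)(C)O | intermediate
23 | (1R,3S,4R,5R,6R,7R,8R,10S)-11-acetoxy-3-[(tert-butyldimethylsilyl)oxy]-5,6-epoxy-1-[(triethylsilyl)oxy]guaian-8-yl (Z)-2-methylbut-2-enoate | C/C=C(/C)C(=O)O[C@@H]1C[C@H](C)[C@]2(O[Si](CC)(CC)CC)C[C@H](O[Si](C)(C)C(C)(C)C)[C@@H](C)[C@]23O[C@@H]3[C@@H]1C(C)(C)OC(C)=O | intermediate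
24 | (1R,3S,4R,5R,6R,7R,8R,10S)-11-acetoxy-5,6-epoxy-1,3-dihydroxyguaian-8-yl (Z)-2-methylbut-2-enoate | C/C=C(/C)C(=O)O[C@@H]1C[C@H](C)[C@]2(O)C[C@H](O)[C@@H](C)[C@]23O[C@@H]3[C@@H]1C(C)(C)OC(C)=O | intermediate
25 | (1R,4S,5R,6R,7R,8R,10S)-11-acetoxy-5,6-epoxy-1-hydroxy-3-oxoguaian-8-yl (Z)-2-methylbut-2-enoate | C/C=C(/C)C(=O)O[C@@H]1C[C@H](C)[C@]2(O)CC(=O)[C@@H](C)[C@]23O[C@@H]3[C@@H]1C(C)(C)OC(C)=O | intermediate
26 | (1R,6R,7S,8R,10S)-11-acetoxy-1,6-dihydroxy-3-oxoguai-4-en-8-yl (Z)-2-methylbut-2-enoate (CNP0273287.1) | C/C=C(/C)C(=O)O[C@@H]1C[C@H](C)[C@]2(O)CC(=O)C(C)=C2[C@H](O)[C@@H]1C(C)(C)OC(C)=O | target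

## Step count and least certain steps

Total: 18 steps. Longest linear sequence: 18 steps, from 1 to 26.

**Step 12 (key step, proposed new method).** Three things can go wrong.
- The extended ammonium enolate may react at its γ-carbon (C5 to C8), giving a five-membered carbocycle and a δ-lactone.
- The slow seven-membered closure may lose to intermolecular aldol or oligomerisation.
- The wrong diastereomer may form. On a seven-membered ring a trans-fused four-membered lactone is not geometrically excluded, and the catalyst has to overrule whatever facial bias C1 and C10 exert.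

Fallback with known chemistry: from 17, DCC coupling with thiophenol gives the S-phenyl thioester F1. Soft enolisation with MgBr2·OEt2 and iPr2NEt at high dilution effects a direct intramolecular thioester aldol to the ring-B β-hydroxy thioester F2, from which the (7S,8R) isomer is separated. MeMgBr/CeCl3 then converts the thioester into the dimethyl carbinol, and the route is rejoined at 19.

**Step 5.** The relative topicity at C1/C10 may be poorly controlled, and the 4,5-disubstituted furan may react slowly because a quaternary centre is being formed, so that protodesilylation by water competes. Fallback: from 7, a Mukaiyama–Michael addition to 3-[(E)-but-2-enoyl]-1,3-oxazolidin-2-one under Cu(OTf)2 with a C2-symmetric tert-butyl bis(oxazoline) ligand uses a two-point-bound acceptor and gives an independent handle on both faces. It leads to the imide F3. Thiolysis with LiSEt gives the S-ethyl thioester F4, and Fukuyama reduction (Et3SiH, Pd/C) returns to 9.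

**Step 1.** The cuprate-derived enolate may equilibrate and expel the β-silyloxy group, or alkylate sluggishly. Fallback: from 1, iodination (I2, pyridine) gives the 2-iodoenone F5. Negishi coupling with the Reformatsky reagent made from 2 and Zn (Pd(PPh3)4) gives the 2-substituted enone F6. Me2CuLi addition followed by protonation (no alkylation needed) then returns to 4.

**Step 13.** The methyl organometallic may enolise C7, or the β-alkoxy methyl ketone formed after the first addition may undergo retro-aldol cleavage of ring B before the second addition. Fallback: from 18, methanolysis (NaOMe, MeOH, 0 °C) gives the β-hydroxy methyl ester F7. Silylation (Me3SiCl, imidazole) gives the C8 trimethylsilyl ether F8, in which no alkoxide can form. MeLi/CeCl3 then gives the carbinol F9, and K2CO3 in MeOH removes the trimethylsilyl group to return to 19.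

**Step 16.** Acylation of the hindered tertiary hydroxyl may be slow, and on prolonged exposure DMAP can isomerise the angelate by conjugate addition–elimination. Fallback that reverses the order of the acylations: from 20, selective silylation of the secondary hydroxyl (Me3SiCl, imidazole, −20 °C) gives F10. Acetylation (Ac2O, DMAP, Et3N, 40 °C), with no angelate present, gives F11. Mild acid (PPTS, MeOH, 0 °C; non-basic to limit acetyl migration) frees C8–OH in F12. Yamaguchi esterification with 21 then returns to 23.

## Further compounds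

F1 | step 12 | S-phenyl thioester of aldehyde acid 17 | O=CC[C@H](C)[C@]1(O[Si](CC)(CC)CC)C[C@H](O[Si](C)(C)C(C)(C)C)[C@@H](C)/C1=C/CC(=O)Sc1ccccc1
F2 | step 12 | ring-B β-hydroxy S-phenyl thioester (C8–OH and C7–C(=O)SPh cis; 1R,3S,4S,7S,8R,10S) | O[C@@H]1C[C@H](C)[C@]2(O[Si](CC)(CC)CC)C[C@H](O[Si](C)(C)C(C)(C)C)[C@@H](C)C2=C[C@@H]1C(=O)Sc1ccccc1
F3 | step 5 | 3-{(3S)-3-[(4S,5S,6aR)-5-[(tert-butyldimethylsilyl)oxy]-4-methyl-2-oxo-4,5,6,6a-tetrahydro-2H-cyclopenta[b]furan-6a-yl]butanoyl}-1,3-oxazolidin-2-one | O=C(C[C@H](C)[C@]12C[C@H](O[Si](C)(C)C(C)(C)C)[C@@H](C)C1=CC(=O)O2)N1CCOC1=O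
F4 | step 5 | S-ethyl (3S)-3-[(4S,5S,6aR)-5-[(tert-butyldimethylsilyl)oxy]-4-methyl-2-oxo-4,5,6,6a-tetrahydro-2H-cyclopenta[b]furan-6a-yl]butanethioate | CCSC(=O)C[C@H](C)[C@]12C[C@H](O[Si](C)(C)C(C)(C)C)[C@@H](C)C1=CC(=O)O2
F5 | step 1 | (S)-4-[(tert-butyldimethylsilyl)oxy]-2-iodocyclopent-2-en-1-one | O=C1C(I)=C[C@@H](O[Si](C)(C)C(C)(C)C)C1
F6 | step 1 | benzyl 2-[(3S)-3-[(tert-butyldimethylsilyl)oxy]-5-oxocyclopent-1-en-1-yl]acetate | O=C1C(CC(=O)OCc2ccccc2)=C[C@@H](O[Si](C)(C)C(C)(C)C)C1
F7 | step 13 | ring-B β-hydroxy methyl ester from methanolysis of 18 (C8–OH, C7–CO2CH3 cis) | O[C@@H]1C[C@H](C)[C@]2(O[Si](CC)(CC)CC)C[C@H](O[Si](C)(C)C(C)(C)C)[C@@H](C)C2=C[C@@H]1C(=O)OC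
F8 | step 13 | C8 trimethylsilyl ether of F7 | C[Si](C)(C)O[C@@H]1C[C@H](C)[C@]2(O[Si](CC)(CC)CC)C[C@H](O[Si](C)(C)C(C)(C)C)[C@@H](C)C2=C[C@@H]1C(=O)OC
F9 | step 13 | C8 trimethylsilyl ether of diol 19 | C[Si](C)(C)O[C@@H]1C[C@H](C)[C@]2(O[Si](CC)(CC)CC)C[C@H](O[Si](C)(C)C(C)(C)C)[C@@H](C)C2=C[C@@H]1C(C)(C)O
F10 | step 16 | C8 trimethylsilyl ether of epoxy diol 20 | C[Si](C)(C)O[C@@H]1C[C@H](C)[C@]2(O[Si](CC)(CC)CC)C[C@H](O[Si](C)(C)C(C)(C)C)[C@@H](C)[C@]23O[C@@H]3[C@@H]1C(C)(C)O
F11 | step 16 | C11 acetate of F10 | C[Si](C)(C)O[C@@H]1C[C@H](C)[C@]2(O[Si](CC)(CC)CC)C[C@H](O[Si](C)(C)C(C)(C)C)[C@@H](C)[C@]23O[C@@H]3[C@@H]1C(C)(C)OC(C)=O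
F12 | step 16 | C11 acetate of epoxy diol 20 with free C8 hydroxyl | O[C@@H]1C[C@H](C)[C@]2(O[Si](CC)(CC)CC)C[C@H](O[Si](C)(C)C(C)(C)C)[C@@H](C)[C@]23O[C@@H]3[C@@H]1C(C)(C)OC(C)=O
A1 | alternative 1 | hydroazulene with C8 hydroxyl, C10 exocyclic methylene, C6/C11 acetonide, C1 triethylsilyl ether and C3 tert-butyldimethylsilyl ether | O[C@@H]1CC(=C)[C@]2(O[Si](CC)(CC)CC)C[C@@H](O[Si](C)(C)C(C)(C)C)C(C)=C2[C@@H]3OC(C)(C)OC(C)(C)[C@H]13
A2 | alternative 2 | cyclopentenone with quaternary C1 tert-butyldimethylsilyl ether, (S)-but-3-en-2-yl group on C1 and 4-methoxybenzyloxymethyl group on C5 | C=C[C@H](C)[C@]1(O[Si](C)(C)C(C)(C)C)CC(=O)C(C)=C1COCc1ccc(OC)cc1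
A3 | alternative 3 | C1,C7-oxygen-bridged hydroazulenone with C8 ketone, C9=C10 enone, C3 silyl ether and C6 dimethylphenylsilyl group | O=C1C=C(C)[C@]23C[C@@H](O[Si](C)(C)C(C)(C)C)[C@H](C)[C@H]2[C@H]([Si](C)(C)c2ccccc2)[C@H]1O3
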